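## Retrosynthetic overview
1. Feature used: ring B (the central ring, O-linked to rings A and C) carries oxygen on C1, C3 and C5 like phloroglucinol, plus the ring C oxygen on C2. Cut into three C2 units, C2/C1 are the CH2/C=O of an aryloxyacetyl group, and C3/C4 and C5/C6 are two alkoxyacetylenes.
2. Last disconnections: the ten O-alkyl groups (BBr3), then the ring A–O bond at the only free OH of ring B (Ullmann coupling; ring A comes from 1,3,5-trimethoxybenzene).
3. Key disconnection: ring B goes back to the aryloxyketene from the ring C–D aryloxyacetyl chloride plus two molecules of ethoxyacetylene.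
4. The acid chloride goes back to 3,5-dimethoxyphenol (iodination, Williamson alkylation with methyl bromoacetate) and 1,3,5-trimethoxybenzene (lithiation, zinc, Negishi coupling for the C–D bond).
5. Ring order: C and D are bought and joined first, B is the only ring built (on the oxygen of ring C), and A is attached last.

Key step: step 6

Remark: Ar = 3,5-dimethoxy-2-(2,4,6-trimethoxyphenyl)phenyl (rings C and D). Ring B numbering is that of overview line 1.
Remark: the target has no stereocentre, and the C–D axis is not stereogenic because ring D is symmetric about it. Only the double-bond geometries of 14–16 carry descriptors.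
Remark: ring A is brought in fully O-methylated. An arylating agent that uncovers a new ortho-aryloxyphenol on ring A (for example a quinone diazide under Rh2(OAc)4) would present a second hydroxyl of the same kind as that of 18, and over-arylation would be expected.

## Route

Step 1
Reactants: 1 3,5-dimethoxyphenol
Product: 2 2-iodo-3,5-dimethoxyphenol
Conditions: NIS (1.0 equiv), CH2Cl2, −20 → 0 °C, dark
Reagents that add atoms: N-iodosuccinimide, O=C1CCC(=O)N1I
Why: Electrophilic aromatic iodination, in which the bulky iodine donor should prefer C2/C6 (between OH and OMe, two equivalent sites) over C4 (between two OMe), one equivalent at low temperature limits di-iodination, and any 4-iodo isomer is removed by chromatography.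

Step 2
Reactants: 2 2-iodo-3,5-dimethoxyphenol; 3 methyl bromoacetate
Product: 4 methyl 2-(2-iodo-3,5-dimethoxyphenoxy)acetate
Conditions: K2CO3, acetone, reflux
Reagents that add atoms: none
Why: Williamson ether synthesis of a phenoxide with an activated primary bromide, which installs the two carbons that become C2 and C1 of ring B and masks the phenol for step 3.

Step 3
Reactants: 5 1,3,5-trimethoxybenzene; 4 methyl 2-(2-iodo-3,5-dimethoxyphenoxy)acetate
Product: 8 methyl 2-[3,5-dimethoxy-2-(2,4,6-trimethoxyphenyl)phenoxy]acetate, via 2,4,6-trimethoxyphenyllithium 6 (not isolated), via 2,4,6-trimethoxyphenylzinc chloride 7 (not isolated)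
Conditions: 5 (1.5 equiv), n-BuLi, THF, 0 °C → rt; ZnCl2, THF, 0 °C → rt; then 4, Pd2(dba)3 (2 mol %), RuPhos (8 mol %), THF/NMP, 70 °C
Reagents that add atoms: none
Why: Directed ortho-lithiation between two methoxy groups, transmetalation to zinc and Negishi coupling, in which the iodine fixes the site of the biaryl bond, bulky dialkylbiarylphosphines are the ligand class known to give tetra-ortho-substituted biaryls, and the arylzinc neither protodemetalates as the boronic acid would nor touches the ester.

Step 4
Reactants: 8 methyl 2-[3,5-dimethoxy-2-(2,4,6-trimethoxyphenyl)phenoxy]acetate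
Product: 9 2-[3,5-dimethoxy-2-(2,4,6-trimethoxyphenyl)phenoxy]acetic acid
Conditions: LiOH·H2O, THF/H2O, rt; then 1 M HCl to pH 2
Reagents that add atoms: lithium hydroxide, [Li+].[OH-]
Why: Saponification of an unhindered methyl ester by acyl–oxygen cleavage, to which the aryl methyl ethers and the biaryl are inert.

Step 5
Reactants: 9 2-[3,5-dimethoxy-2-(2,4,6-trimethoxyphenyl)phenoxy]acetic acid
Product: 10 2-[3,5-dimethoxy-2-(2,4,6-trimethoxyphenyl)phenoxy]acetyl chloride
Conditions: 1-chloro-N,N,2-trimethylprop-1-en-1-amine (1.1 equiv), CH2Cl2, 0 °C → rt; volatiles removed, used crude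
Reagents that add atoms: 1-chloro-N,N,2-trimethylprop-1-en-1-amine, CC(C)=C(Cl)N(C)C
Why: Neutral acid chloride formation with an α-chloroenamine, chosen because it liberates no HCl and avoids (COCl)2 and the Vilsmeier species from DMF, which could acylate or formylate the four free positions of the two phloroglucinol ether rings; the amide by-product is inert to ketenes.

Step 6
Reactants: 10 2-[3,5-dimethoxy-2-(2,4,6-trimethoxyphenyl)phenoxy]acetyl chloride; 11 ethoxyacetylene (two molecules incorporated)
Product: 18 3,5-diethoxy-2-[3,5-dimethoxy-2-(2,4,6-trimethoxyphenyl)phenoxy]phenol, via aryloxyketene 12 (not isolated), via 4-aryloxy-3-ethoxycyclobutenone 13 (not isolated), via vinylketene 14 (not isolated), via 4-alkenyl-3-ethoxycyclobutenone 15 (not isolated), via dienylketene 16 (not isolated), via cyclohexa-2,4-dienone 17 (not isolated)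
Conditions: 11 (5 equiv), Et3N (1.2 equiv, added over 2 h), PhMe, 0 °C → rt; Et3N·HCl filtered off under Ar; fresh 11 (5 equiv), sealed tube, 80 °C; excess 11 vented, 110 °C
Reagents that add atoms: none
Why: Proposed new method: Et3N takes HCl from 10 to give aryloxyketene 12, the nucleophilic CH end of 11 bonds to its carbonyl carbon and the [2+2] adduct is cyclobutenone 13; at 80 °C 13 should undergo conrotatory 4π opening with the aryloxy donor turning outward to vinylketene 14, which takes up the second 11 in the same orientation to give 15. Reversible 4π opening of 15 gives dienylketene 16, of which only the isomer with a cis chain about the central double bond reacts on. Ring B closes by 6π electrocyclisation between the ketene carbon and the aryloxy-bearing CH of 16 (inside substituent H), and enolisation of dienone 17 gives phenol 18, so that C2–C3, C4–C5 and C6–C1 are new bonds and C1–C2 is the old acetyl bond, broken and made again. The closest known reaction types are the [2+2] cycloaddition of ketenes generated from acid chlorides and Et3N with alkoxyacetylenes and the Danheiser benzannulation of cyclobutenones with alkynyl ethers; running the two in sequence without isolation and using a 4-aryloxy-3-alkoxycyclobutenone as vinylketene source are the untested parts. No stereocentre remains, since the sp3 carbons of 13, 15 and 17 (all racemic) end as aromatic carbons. The step needs head-to-tail orientation in both cycloadditions, which the opposed polarity of ketene (electrophilic C=O carbon) and ynol ether (nucleophilic CH) secures, and this leaves the one free OH on C1 beside the aryloxy carbon C2 and the ethoxy groups on C3 and C5.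

Step 7
Reactants: 5 1,3,5-trimethoxybenzene
Product: 19 2-iodo-1,3,5-trimethoxybenzene
Conditions: NIS (1.0 equiv), MeCN, rt, dark
Reagents that add atoms: N-iodosuccinimide, O=C1CCC(=O)N1I
Why: Electrophilic aromatic iodination of an arene whose three free positions are equivalent, with one equivalent of reagent and the steric load of the first iodine holding the reaction at the mono-iodide.

Step 8
Reactants: 18 3,5-diethoxy-2-[3,5-dimethoxy-2-(2,4,6-trimethoxyphenyl)phenoxy]phenol; 19 2-iodo-1,3,5-trimethoxybenzene
Product: 20 1,5-diethoxy-2-[3,5-dimethoxy-2-(2,4,6-trimethoxyphenyl)phenoxy]-3-(2,4,6-trimethoxyphenoxy)benzene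
Conditions: 19 (2 equiv), CuI (20 mol %), picolinic acid (40 mol %), K3PO4 (3 equiv), DMSO, 100 °C, Ar
Reagents that add atoms: none
Why: Ullmann-type diaryl ether synthesis, in which the phenoxide of 18 (a single OH with only one ortho substituent) couples with the aryl iodide under the CuI/picolinic acid system developed for ortho-substituted partners, and no other O–H or C–halogen bond competes.

Step 9
Reactants: 20 1,5-diethoxy-2-[3,5-dimethoxy-2-(2,4,6-trimethoxyphenyl)phenoxy]-3-(2,4,6-trimethoxyphenoxy)benzene
Product: 21 target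
Conditions: BBr3 (20 equiv), CH2Cl2, −78 °C → rt, Ar; H2O, 0 °C; work-up with degassed solvents
Reagents that add atoms: none
Why: Lewis-acid ether cleavage, in which boron binds each alkoxy oxygen and bromide attacks the alkyl carbon (SN2), so the eight methyl and two ethyl groups leave while the two diaryl ether bonds and the biaryl bond, which offer no sp3 carbon, stay.

## Compound list
1 | 3,5-dimethoxyphenol | COc1cc(O)cc(OC)c1 | starting material
2 | 2-iodo-3,5-dimethoxyphenol | COc1cc(O)c(I)c(OC)c1 | intermediate
3 | methyl bromoacetate | COC(=O)CBr | starting material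
4 | methyl 2-(2-iodo-3,5-dimethoxyphenoxy)acetate | COC(=O)COc1cc(OC)cc(OC)c1I | intermediate
5 | 1,3,5-trimethoxybenzene | COc1cc(OC)cc(OC)c1 | starting material
6 | 2,4,6-trimethoxyphenyllithium (not isolated) | [Li]c1c(OC)cc(OC)cc1OC | intermediate
7 | 2,4,6-trimethoxyphenylzinc chloride (not isolated) | Cl[Zn]c1c(OC)cc(OC)cc1OC | intermediate
8 | methyl 2-[3,5-dimethoxy-2-(2,4,6-trimethoxyphenyl)phenoxy]acetate | COC(=O)COc1cc(OC)cc(OC)c1-c1c(OC)cc(OC)cc1OC | intermediate
9 | 2-[3,5-dimethoxy-2-(2,4,6-trimethoxyphenyl)phenoxy]acetic acid | OC(=O)COc1cc(OC)cc(OC)c1-c1c(OC)cc(OC)cc1OC | intermediate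
10 | 2-[3,5-dimethoxy-2-(2,4,6-trimethoxyphenyl)phenoxy]acetyl chloride | ClC(=O)COc1cc(OC)cc(OC)c1-c1c(OC)cc(OC)cc1OC | intermediate
11 | ethoxyacetylene | CCOC#C | starting material
12 | (ArO)ketene, 2-(aryloxy)ethen-1-one (not isolated) | O=C=COc1cc(OC)cc(OC)c1-c1c(OC)cc(OC)cc1OC | intermediate
13 | 4-(ArO)-3-ethoxycyclobut-2-en-1-one, racemic (not isolated) | CCOC1=CC(=O)C1Oc1cc(OC)cc(OC)c1-c1c(OC)cc(OC)cc1OC | intermediate
14 | 4-(ArO)-3-ethoxybuta-1,3-dien-1-one, ArO trans to the ketene-bearing carbon across C3=C4 (not isolated) | O=C=C/C(OCC)=C/Oc1cc(OC)cc(OC)c1-c1c(OC)cc(OC)cc1OC | intermediate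
15 | 4-[2-(ArO)-1-ethoxyethenyl]-3-ethoxycyclobut-2-en-1-one, racemic, alkene geometry as in 14 (not isolated) | O=C1C=C(OCC)C1/C(OCC)=C/Oc1cc(OC)cc(OC)c1-c1c(OC)cc(OC)cc1OC | intermediate
16 | 6-(ArO)-3,5-diethoxyhexa-1,3,5-trien-1-one, chain cis about C3=C4, ArO trans to C4 about C5=C6 (not isolated) | O=C=C/C(OCC)=C\C(OCC)=C\Oc1cc(OC)cc(OC)c1-c1c(OC)cc(OC)cc1OC | intermediate
17 | 6-(ArO)-3,5-diethoxycyclohexa-2,4-dien-1-one, racemic (not isolated) | O=C1C=C(OCC)C=C(OCC)C1Oc1cc(OC)cc(OC)c1-c1c(OC)cc(OC)cc1OC | intermediate
18 | 3,5-diethoxy-2-[3,5-dimethoxy-2-(2,4,6-trimethoxyphenyl)phenoxy]phenol (rings B, C, D) | CCOc1cc(O)c(Oc2cc(OC)cc(OC)c2-c2c(OC)cc(OC)cc2OC)c(OCC)c1 | intermediate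
19 | 2-iodo-1,3,5-trimethoxybenzene | COc1cc(OC)c(I)c(OC)c1 | intermediate
20 | 1,5-diethoxy-2-[3,5-dimethoxy-2-(2,4,6-trimethoxyphenyl)phenoxy]-3-(2,4,6-trimethoxyphenoxy)benzene | CCOc1cc(OCC)c(Oc2cc(OC)cc(OC)c2-c2c(OC)cc(OC)cc2OC)c(Oc2c(OC)cc(OC)cc2OC)c1 | intermediate
21 | target | Oc1cc(O)c(Oc2cc(O)cc(O)c2Oc2cc(O)cc(O)c2-c2c(O)cc(O)cc2O)c(O)c1 | target

Total step count: 9. Longest linear sequence: 8 (steps 1–6, 8, 9).

## Steps most likely to fail

**Step 6.** Three processes threaten this step.
- The aryloxyketene may dimerise, or be captured by amine or chloride, before the first cycloaddition.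
- The vinylogous-ester-stabilised cyclobutenone may open so slowly that retro-ene loss of ethylene from ethoxyacetylene takes over.
- Ketene intermediates may O-acylate the product phenol. Basic methanolysis of the crude would undo this.

The fallback uses known chemistry and buys ring B instead of building it. It sets out from 2.
- Benzylation (BnBr, K2CO3, DMF) gives 1-benzyloxy-2-iodo-3,5-dimethoxybenzene F1.
- One portion of F1 is coupled with zinc reagent 7 under the conditions of step 3 to give 1-benzyloxy-3,5-dimethoxy-2-(2,4,6-trimethoxyphenyl)benzene F2.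
- Hydrogenolysis (H2, Pd/C, EtOAc) frees 3,5-dimethoxy-2-(2,4,6-trimethoxyphenyl)phenol F3.
- Ullmann coupling of F3 with a second portion of F1 (CuI, picolinic acid, K3PO4, DMSO, 110 °C, more copper if needed) gives 1-benzyloxy-3,5-dimethoxy-2-[3,5-dimethoxy-2-(2,4,6-trimethoxyphenyl)phenoxy]benzene F4.
- A second hydrogenolysis gives 3,5-dimethoxy-2-[3,5-dimethoxy-2-(2,4,6-trimethoxyphenyl)phenoxy]phenol F5, the dimethyl analogue of 18.
- Coupling with 19 as in step 8 gives 1,5-dimethoxy-2-[3,5-dimethoxy-2-(2,4,6-trimethoxyphenyl)phenoxy]-3-(2,4,6-trimethoxyphenoxy)benzene F6.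
- BBr3 as in step 9 brings the fallback back to the route at 21.

**Step 8.** Copper may insert too slowly into the electron-rich, doubly ortho-methoxylated iodide. Hydrodeiodination of 19 and oxidative decay of the phenoxide of 18 would then outrun C–O bond formation.

The fallback reverses the polarity of the A–O–B bond. It sets out from 18.
- Tf2O and pyridine in CH2Cl2 at 0 °C give 3,5-diethoxy-2-[3,5-dimethoxy-2-(2,4,6-trimethoxyphenyl)phenoxy]phenyl trifluoromethanesulfonate F7.
- The reacting carbon of F7 is meta to both ethoxy groups and has only one ortho neighbour.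
- Palladium-catalysed C–O coupling of the Buchwald–Hartwig type follows, with commercial 2,4,6-trimethoxyphenol (Pd(OAc)2, t-BuXPhos, K3PO4, PhMe, 100 °C).
- This supplies the bridging oxygen from ring A and returns to the route at 20.

**Step 3.** Transmetalation and reductive elimination may be sluggish at a palladium centre that must hold two aryl groups with four ortho oxygens. Protodezincation, homocoupling of 7 and hydrodeiodination of 4 would then take over.

The fallback replaces cross-coupling by ligand coupling on lead. It sets out from 5 and 1.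
- Direct plumbation of 5 with Pb(OAc)4 in CHCl3 gives 2,4,6-trimethoxyphenyllead triacetate F8.
- F8 arylates an excess of phenol 1 in CHCl3/pyridine at 40–60 °C (Pinhey arylation).
- Delivery of the aryl group from an oxygen-bound lead intermediate should favour the ortho carbon. The product is the biaryl phenol F3, already met in the fallback to step 6.
- Williamson alkylation with 3 (K2CO3, acetone) returns to the route at 8.

## Further compounds
F1 | step 6 | 1-benzyloxy-2-iodo-3,5-dimethoxybenzene | COc1cc(OCc2ccccc2)c(I)c(OC)c1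
F2 | step 6 | 1-benzyloxy-3,5-dimethoxy-2-(2,4,6-trimethoxyphenyl)benzene | COc1cc(OCc2ccccc2)c(-c2c(OC)cc(OC)cc2OC)c(OC)c1
F3 | step 6 | 3,5-dimethoxy-2-(2,4,6-trimethoxyphenyl)phenol | COc1cc(O)c(-c2c(OC)cc(OC)cc2OC)c(OC)c1
F4 | step 6 | 1-benzyloxy-3,5-dimethoxy-2-[3,5-dimethoxy-2-(2,4,6-trimethoxyphenyl)phenoxy]benzene | COc1cc(OCc2ccccc2)c(Oc2cc(OC)cc(OC)c2-c2c(OC)cc(OC)cc2OC)c(OC)c1
F5 | step 6 | 3,5-dimethoxy-2-[3,5-dimethoxy-2-(2,4,6-trimethoxyphenyl)phenoxy]phenol | COc1cc(O)c(Oc2cc(OC)cc(OC)c2-c2c(OC)cc(OC)cc2OC)c(OC)c1
F6 | step 6 | 1,5-dimethoxy-2-[3,5-dimethoxy-2-(2,4,6-trimethoxyphenyl)phenoxy]-3-(2,4,6-trimethoxyphenoxy)benzene | COc1cc(OC)c(Oc2cc(OC)cc(OC)c2-c2c(OC)cc(OC)cc2OC)c(Oc2c(OC)cc(OC)cc2OC)c1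
F7 | step 8 | 3,5-diethoxy-2-[3,5-dimethoxy-2-(2,4,6-trimethoxyphenyl)phenoxy]phenyl trifluoromethanesulfonate | CCOc1cc(OCC)c(Oc2cc(OC)cc(OC)c2-c2c(OC)cc(OC)cc2OC)c(OS(=O)(=O)C(F)(F)F)c1
F8 | step 3 | 2,4,6-trimethoxyphenyllead triacetate | CC(=O)O[Pb](OC(C)=O)(OC(C)=O)c1c(OC)cc(OC)cc1OC
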